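Over 4.0 d at constant temperature, solid Q leaves by two exits: it dissolves to Z, or it pairs to Q2.

Q 21 mM; E 1.4 mM (held); time 4.0 d

- amount of Z.D and J together at 4.0 d, in percent of the Q charged
- the change that raises the amount of Z.D and J together at 4.0 d, in percent of the Q charged most ("none" if none brings more than 2 percentage points) (theta / zeta / alpha / epsilon / none)
- amount of Z.D and J together at 4.0 d, in percent of the Q charged, after epsilon

- theta: doubling the solubility in step 3, all else as stated
- zeta: doubling the solubility in step 1, all else as stated
- alpha: doubling the dissolution coefficient of step 3, all else as stated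
- epsilon: doubling the saturation concentration of E, all else as stated

- percentages count the Q that a species holds: one Q2 counts as two
- Z.D is meant together with its J
- a doubled species enters its step squared and goes two at a time
- solid, in amounts per volume of the solution: Q, J
- at the start none of D is dissolved
- at the start none of Q is in solution
- run time (flask): 4.0 d

    Q ⇌ Z, rate k1*(cs1 - [Z]) while solid is left; crystals form when [Z] > cs1 (cs1 = 14 mM, k1 = 3.8 × 10⁻⁴ min⁻¹)
    Z + D → Z.D (k2 = 0.63 L mol⁻¹ min⁻¹)
    J ⇌ Z.D, rate k3*(cs3 - [Z.D]) while solid is left; crystals form when [Z.D] > cs3 (cs3 = 0.61 mM, k3 = 0.020 min⁻¹)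
    E ⇌ D, rate k4*(csat - [D]) (k4 = 0.39 min⁻¹, csat = 1.4 mM)
    2 Q → Q2 (k5 = 0.043 L mol⁻¹ min⁻¹)

I reckon rates first. Dissolution starts at v = 0.00532 mM min⁻¹. Pairing, counted per Q, starts at w = 0.0379 mM min⁻¹, which is 7.12 times v. Pairing goes with the square of Q, so at half the charge w has fallen to a quarter of its start. Let s = v/(v + w), the part of the Q being lost at a given moment that dissolves (the selectivity). It climbs as the solid is spent:

s at the start = 12.3%

s at half the charge = 35.9%

s at the last of the solid = 100%

S = (first + 4 × middle + last)/6 = 42.7%

S is my dissolving share, the mean of s over the charge. A finer mean, taken at quarter points, gives 45.1%, so the coarse mean costs 2.4 percentage points. Dissolved Z lowers v, which pulls the other way, so I keep S.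

The solid then lasts about 1.17 d. With D taken at 1.4 mM, Z has a pseudo-first-order half-life of 0.546 d. The remaining time is 5.18 half-lives, so nearly all of the Z becomes Z.D, and I expect y near S. Doubling the solubility of Q doubles v and gives S = 55.6%, which is more than now. The other changes touch no term of S, so I choose zeta and put yb near y.

The forecast gives 42% (38% to 45%), zeta, and 43% (40% to 47%): “The Q dimerisation outruns dissolution”.

The simulation gives 42.3%, zeta with a gain of 13 points, and 43.6%.

In this flask the net dissolution of Q up to 4.0 d is 43.0% of the charge, against S of 42.7%. In the neighbour flask with 36 mM of Q, S is 28.1%, and the run holds 27.7% as Z.D, J and Z together. The y of that neighbour flask, 27.1%, lies below the forecast's low end of 38%, so the forecast's range fails at that charge. This flask at 4.00 d holds Q at 0% and Z at 0.757%, and Q2 stands at 57.0%, as it does at 40.0 d. At 40.0 d, ten times the time, y reaches 43.0%, a further 0.70 points.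

The numbers were drawn at random within sensible limits; the result is computed.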